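The readings were generated by integration for an exercise; noise was put on by code.

Two questions come first for the substrate in the teal flask: where does it stop, and how long does it take to get there?

the same everywhere: substrate 0.033 M

| flask | reagent | base | scavenger | remark | time |
|---|---|---|---|---|---|
| teal | 1 equiv | 0.050 equiv | 1.2 equiv | the very flask that is asked about, followed so far |  |
| red | 1 equiv | 0.050 equiv | 0.60 equiv | run made earlier |  |
| flask | 1.00 equiv | 0.0500 equiv | 1.20 equiv |  | 10 d |

- teal (time / d: substrate / %, product / %): 0.250: 88.4, 0; 0.833: 69.7, 1.1; 1.25: 60.0, 0; 2.00: 53.6, 0.8; 3.00: 44.0, 0; 4.00: 44.3, 0.8; 5.00: 41.9, 0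
- red (time / d: substrate / %, product / %): 0.500: 80.5, 1.2; 1.67: 57.0, 0; 3.00: 46.4, 0; 4.00: 44.3, 2.5; 6.00: 42.7, 1.2; 8.00: 41.1, 0; 10.0: 42.4, 0.8

(standard deviation of a reading: 1 percentage point)

- the analysis behind the earlier runs scatters by 1 percentage point, standard deviation
- what has gone from substrate into another species counts as reacted, even if it can come back
- the earlier runs do not show how much of reagent is bound; that part of a forecast is a guess

1. part of the substrate that has reacted at 10 d
2. share of the unused reagent that is free and not bound as idle adduct, at 10 d

Where it stops: from 6.00 d to 10.0 d the red flask reads 42.7%, 41.1% and 42.4% of its substrate, on average 42.1%, and the teal flask, with twice the scavenger, already reads 41.9% at 5.00 d.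

How long it takes: the teal reading of 69.7% at 0.833 d leaves 47.7% of the starting distance to that plateau. So the distance halves in about 0.780 d. We call this the half-time of approach, the half-life of a first-order relaxation: each such interval halves what remains of the distance.

Does the clock still matter at the asked time? In the teal flask, 10 d is 12.8 half-times, so we take the relaxation as over and commit to the plateau: 57.9% reacted. The runs do not show bound reagent, and we put no number on it.

The forecast gives 58% reacted and 42% free reagent, saying of the latter: “This is a guess, since reagent binding was never measured”.

The teal flask gives 58.6% reacted and >99.9% free reagent, with 58.0% of the substrate charged standing as dormant form and the idle adduct at 6.02 × 10⁻⁸ M.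

    substrate + reagent + released group → product + 2 released group (k = 0.0950 L² mol⁻² s⁻¹)
    substrate + reagent → product + released group (k = 3.90 × 10⁻⁷ L mol⁻¹ s⁻¹)
    base + released group ⇌ salt, settled at all times (K = 4.20 × 10⁵ L mol⁻¹)
    reagent + released group ⇌ idle adduct, settled at all times (K = 15.0 L mol⁻¹)
    scavenger + released group → scavenged by-product (k = 0.0330 L mol⁻¹ s⁻¹)
    substrate ⇌ dormant form (K = 1.40, k = 5.60 × 10⁻⁶ s⁻¹)

Our half-time puts the teal flask at 51.6% reacted at 2.50 d, and it has used 51.1%. A neighbour flask charged with 0.250 equiv of reagent goes through the same substrate step, whose equation holds no reagent, so we carry the half-time over: 12.8 half-times again, hence 57.9%. The computed flask gives 58.4%.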